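## Structural features

Vismiaphenone D (22) is an achiral benzophenone in which a hexasubstituted ring A and a 4-hydroxyphenyl ring B are joined only through the ketone carbon. Ring A carries the ketone at C1, free hydroxyls at C2 and C6, a methoxy group at C4 and 3-methylbut-2-enyl (prenyl) groups at C3 and C5, so a mirror plane runs through C1 and C4. There is no stereocentre, hence no adjacent stereocentres to control. The fragile elements are the two prenyl groups, each ortho to a phenolic hydroxyl: protic or Lewis acids can close them to 2,2-dimethylchromans or add HX across the double bond. The real difficulty is regiochemical: a fully substituted ring, three oxygens of which exactly one is methylated, and two prenyl groups that electrophilic prenylation of a phloroglucinol places poorly. The key step exploits the fact that C2 to C5 of ring A, with oxygens at C2 and C4 and prenyl groups at C3 and C5, have the pattern of a 2,4-dialkylated cyclohexane-1,3-dione, while C1 and C6, with the aroyl group and the third oxygen, are the two carbons of an alkoxy ynone. A cyclohexadiene made from the dione is joined to the ynone across C1-C2 and C5-C6, and the two spare ring carbons leave as ethylene; this atom mapping was checked and is self-consistent. Two design choices follow from the structure: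

- **O6 as an isopropyl ether, O2 as an acetal.** A boron halide is helped by ketone chelation only for the first of two ortho ethers, so a primary alkyl ether at O6 would probably survive once O2 is freed; a secondary alkyl ether is cleaved without chelation.
- **O4 as a tert-butyldimethylsilyl ether.** A trimethylsilyl ether would be too labile for the diene and the cycloadduct to be purified.

## Logic of the disconnections

**22 from 21.** Three O-alkyl bonds are cut: the acetal O-CH2 bonds at O2 and O4' and the O-CH bond of the isopropyl ether at O6. They are cut last because the free ortho-prenyl phenols are the most acid-sensitive form of the molecule. The forward step needs one Lewis acid to cleave acetals and a secondary alkyl ether at low temperature while sparing the methyl ether at O4 and both prenyl groups.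

**21 from 19.** The O4-CH3 bond is cut and replaced by O4-Si. O4 is thus the only ring A oxygen bearing a fluoride-labile group, so methylation is unambiguous. The forward step (through 20) must free and alkylate one hindered phenoxide in one flask.

**19 from 8 and 17.** The ring bonds C1-C2 and C5-C6 are cut and a two-carbon bridge is added back between C2 and C5, giving 18 and then the two partners. This removes the aromatic ring and all six of its substituent problems at once: every substituent is already fixed on 8 or 17. The forward step needs a regioselective [4+2] cycloaddition between two fully substituted diene termini and a tetrasubstituted alkyne, followed by loss of ethylene.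

**8 from 6.** The O-Si bond at the future O4 is cut. The forward step needs kinetic deprotonation of 6 at the prenyl-bearing carbon (through 7) and silylation on oxygen.

**6 from 4 and 2.** The C-CH2 bond of the prenyl group at the future C5 is cut. Alkylation of the cross-conjugated enolate 5 places this group with full positional control; the forward step needs kinetic deprotonation on the ketone side of the vinylogous ester.

**4 from 3.** The O-CH2 bond of the acetal at the future O2 is cut. The dione is symmetric, so either oxygen gives the same product; the forward step must be basic, because acid closes the enol onto the prenyl double bond.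

**3 from 1 and 2.** The C2-CH2 bond of the first prenyl group is cut, leading to two commodity chemicals. The forward step must favour C- over O-alkylation.

**17 from 16.** The ketone is taken back to the carbinol, because the alkynyl ether anion adds cleanly to an aldehyde. The forward oxidation must be neutral, as both 16 and 17 are acid-sensitive.

**16 from 14 and 10.** The bond between the carbinol carbon and the alkyne is cut, giving 10 and the alkynyl anion 15, which is made in the flask from 14.

**14 from 11 and 12.** The O-C(vinyl) bond is cut. This sets the secondary alkyl group on O6 from a bulk alcohol; the forward step passes through 13, which must never be isolated.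

**10 from 9.** The acetal O-CH2 bond at O4' is cut. The phenol of ring B must be masked through the organolithium step and the methylation of step 10.

## Other disconnections considered

**Alternative 1:** The cut goes through ring B: C1'-C6' and C2'-C3' are broken, leaving the ring A ethynyl ketone 1-[4-methoxy-2,6-bis(methoxymethoxy)-3,5-bis(3-methylbut-2-enyl)phenyl]prop-2-yn-1-one A1 and (E)-1-methoxy-3-(trimethylsilyloxy)buta-1,3-diene A2. Forward, A1 and A2 would be heated; the [4+2] adduct would lose its methoxy group as methanol and give [4-methoxy-2,6-bis(methoxymethoxy)-3,5-bis(3-methylbut-2-enyl)phenyl][4-(trimethylsilyloxy)phenyl]methanone A3.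
- In its favour: a terminal ynone and a diene with unsubstituted termini are far closer to established benzannulations than step 9, so on reliability of the key step this alternative is the better one. Its end-game needs only mild acid, which is also better than step 11.
- Against it: ring B is the trivial ring, available ready-made as in 9. The whole difficulty of ring A is pushed into A1, which would need stepwise prenylation and metalation of a phloroglucinol ether, plus attachment of the acyl group between two ortho substituents.
- Comparison: the mechanisms are of the same family (cycloaddition, then aromatising loss of a small molecule), so the two are equal there. Structurally the chosen plan spends its key step on the ring that carries all the problems; A1 would probably take seven or more steps, so the alternative is expected to be longer.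

**Alternative 2:** The cut is the single ring A bond C1-C6. The precursor is the pyrone 4-methoxy-6-{2-[4-(methoxymethoxy)phenyl]-2-oxoethyl}-3,5-bis(3-methylbut-2-enyl)pyran-2-one A4. Forward, Mg(OMe)2 in methanol would open it to methyl (2E)-3-methoxy-7-[4-(methoxymethoxy)phenyl]-2,4-bis(3-methylbut-2-enyl)-5,7-dioxohept-2-enoate A5, whose aroylmethyl carbon would acylate the ester carbon (Claisen condensation) and give, after enolisation, [2,6-dihydroxy-4-methoxy-3,5-bis(3-methylbut-2-enyl)phenyl][4-(methoxymethoxy)phenyl]methanone A6.
- In its favour: the methyl ether at O4 is present from the start and both ortho hydroxyls emerge free, so no ether on ring A has to be cleaved. This is better than steps 10 and 11. No regiochemical question arises in the ring closure, which is at least equal to the chosen plan, and the conditions are mild.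
- Against it: A4 needs two prenyl groups on a 4-methoxypyrone and an aroylmethyl side chain, a substitution pattern with no direct entry. A5 has an acidic CH between a ketone and an enol ether, so re-lactonisation and retro-Claisen cleavage compete with closure.
- Comparison: it forms one bond where the chosen plan forms two and a ring, so its key step is less convergent. Its step count depends wholly on the route to A4 and is unlikely to be lower.

**Alternative 3:** The cuts are the two bonds to the ketone carbon. The components are the iodide 2-iodo-5-methoxy-1,3-bis(methoxymethoxy)-4,6-bis(3-methylbut-2-enyl)benzene A7, carbon monoxide A8 and 4-hydroxyphenylboronic acid A9. Forward, these would combine under PdCl2(IPr)(3-chloropyridine) and Cs2CO3 to give (4-hydroxyphenyl)[4-methoxy-2,6-bis(methoxymethoxy)-3,5-bis(3-methylbut-2-enyl)phenyl]methanone A10.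
- In its favour: it is the most convergent of the four plans, which is better than the chosen one. Carbonylative coupling of doubly ortho-substituted aryl iodides with a bulky carbene ligand on palladium is a known reaction type, and the end-game is a single mild acid step, again better than step 11.
- Against it: A7 needs iodine between the two acetals and prenyl groups at the two other positions, so three successive directed metalations in a fixed order. The free phenoxide of A9 can capture the acylpalladium intermediate as an ester, and oxidative addition to so electron-rich and hindered an iodide would be slow.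
- Comparison: step count is estimated to be about equal. The chosen plan fixes both prenyl positions by enolate alkylation on a saturated ring, whereas this one relies on the order of arene metalations.

Key step: step 9

Assumption: intermediates 6, 16 and 18 contain stereocentres but are used as racemates, since every stereocentre is destroyed before the achiral target 22 is reached.

## Route

**Step 1**
Reactants: 1 cyclohexane-1,3-dione; 2 1-bromo-3-methylbut-2-ene (prenyl bromide)
Product: 3 2-(3-methylbut-2-enyl)cyclohexane-1,3-dione
Conditions: KOH (1.0 equiv), H2O, 0 °C → rt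
Reagents that add atoms: none
Why: C-alkylation of a cyclic 1,3-dione enolate with an allylic bromide; in water the enolate oxygens are hydrogen-bonded, which favours reaction at C2, and the acidic product can be separated from O-alkylated and dialkylated material by extraction into aqueous base.

**Step 2**
Reactants: 3 2-(3-methylbut-2-enyl)cyclohexane-1,3-dione
Product: 4 3-(methoxymethoxy)-2-(3-methylbut-2-enyl)cyclohex-2-en-1-one
Conditions: MOMCl (1.3 equiv), iPr2NEt (1.5 equiv), CH2Cl2, 0 °C → rt
Reagents that add atoms: chloromethyl methyl ether, COCCl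
Why: O-alkylation of the vinylogous acid by a hard, oxocarbenium-like electrophile gives the vinylogous ester; the two oxygens are equivalent, and the basic medium avoids acid-catalysed closure of the enol onto the prenyl double bond.

**Step 3**
Reactants: 4 3-(methoxymethoxy)-2-(3-methylbut-2-enyl)cyclohex-2-en-1-one; 2 1-bromo-3-methylbut-2-ene
Product: 6 3-(methoxymethoxy)-2,6-bis(3-methylbut-2-enyl)cyclohex-2-en-1-one (racemic), via lithium dienolate 5 (not isolated)
Conditions: LiN(iPr)2 (1.1 equiv), THF, −78 °C; then 2 (1.2 equiv), −78 → 0 °C
Reagents that add atoms: none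
Why: Stork-Danheiser alkylation: kinetic deprotonation of a vinylogous ester occurs on the ketone side (C6), and the cross-conjugated enolate is alkylated there by SN2 attack on the allylic bromide; the new stereocentre is racemic and is erased in step 4.

**Step 4**
Reactants: 6 3-(methoxymethoxy)-2,6-bis(3-methylbut-2-enyl)cyclohex-2-en-1-one
Product: 8 3-(tert-butyldimethylsilyloxy)-1-(methoxymethoxy)-2,4-bis(3-methylbut-2-enyl)cyclohexa-1,3-diene, via lithium dienolate 7 (not isolated)
Conditions: LiN(iPr)2 (1.2 equiv), THF, −78 °C; TBSCl (1.3 equiv), DMPU, −78 → 0 °C; pentane, filtration; Et3N-deactivated SiO2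
Reagents that add atoms: tert-butyldimethylsilyl chloride, CC(C)(C)[Si](C)(C)Cl
Why: a second kinetic deprotonation removes the remaining C6 hydrogen, and the hard silyl chloride traps the enolate on oxygen (silyl enol ether formation); the result is a ring-locked s-cis 1-alkoxy-3-silyloxy diene that should survive rapid chromatography on deactivated silica.

**Step 5**
Reactants: 9 4-hydroxybenzaldehyde
Product: 10 4-(methoxymethoxy)benzaldehyde
Conditions: MOMCl (1.2 equiv), iPr2NEt (1.5 equiv), CH2Cl2, 0 °C → rt
Reagents that add atoms: chloromethyl methyl ether, COCCl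
Why: standard O-alkylation of a phenol to its methoxymethyl acetal, which tolerates the organolithium of step 7 and the fluoride and methyl iodide of step 10.

**Step 6**
Reactants: 11 propan-2-ol; 12 trichloroethylene
Product: 14 2-[(E)-1,2-dichloroethenoxy]propane, via dichloroacetylene 13 (not isolated)
Conditions: KH (1.2 equiv), THF, 0 °C; then Cl2C=CHCl (1.05 equiv), −50 °C → rt, under Ar
Reagents that add atoms: none
Why: the potassium alkoxide dehydrochlorinates trichloroethylene to dichloroacetylene 13, adds to it in anti fashion, and the vinyl anion is protonated by more trichloroethylene (chain process) to give the (E)-1,2-dichlorovinyl ether; 13 is toxic and air-sensitive and is consumed as it forms.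

**Step 7**
Reactants: 14 2-[(E)-1,2-dichloroethenoxy]propane; 10 4-(methoxymethoxy)benzaldehyde
Product: 16 1-[4-(methoxymethoxy)phenyl]-3-(propan-2-yloxy)prop-2-yn-1-ol (racemic), via lithium alkoxyethynide 15 (not isolated)
Conditions: n-BuLi (2.2 equiv), THF, −78 → −40 °C; then 10, −78 °C; aq. NaHCO3 quench
Reagents that add atoms: none
Why: n-BuLi effects dehydrochlorination and chlorine-lithium exchange to give the lithium alkoxyacetylide 15, which adds 1,2 to the aldehyde; the quench is kept basic because acid triggers Meyer-Schuster rearrangement of such carbinols to unsaturated esters.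

**Step 8**
Reactants: 16 1-[4-(methoxymethoxy)phenyl]-3-(propan-2-yloxy)prop-2-yn-1-ol
Product: 17 1-[4-(methoxymethoxy)phenyl]-3-(propan-2-yloxy)prop-2-yn-1-one
Conditions: MnO2 (activated, 15 equiv), CH2Cl2, rt; filtration through Celite
Reagents that add atoms: none
Why: MnO2 oxidises a benzylic and propargylic carbinol under neutral, non-aqueous conditions, which suits a push-pull ynone that adds water and other nucleophiles readily.

**Step 9**
Reactants: 8 3-(tert-butyldimethylsilyloxy)-1-(methoxymethoxy)-2,4-bis(3-methylbut-2-enyl)cyclohexa-1,3-diene; 17 1-[4-(methoxymethoxy)phenyl]-3-(propan-2-yloxy)prop-2-yn-1-one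
Product: 19 [4-(tert-butyldimethylsilyloxy)-2-(methoxymethoxy)-3,5-bis(3-methylbut-2-enyl)-6-(propan-2-yloxy)phenyl][4-(methoxymethoxy)phenyl]methanone, via bicyclo[2.2.2]octadiene adduct 18 (not isolated)
Conditions: 8 (1.0 equiv), 17 (1.5 equiv), BHT (5 mol %), toluene (2 M), 80 °C; then mesitylene, 150 °C, Ar stream
Reagents that add atoms: none
Why: Diene 8 is a ring-locked s-cis 1-alkoxy-3-silyloxy diene whose largest HOMO coefficient lies on the prenyl-bearing terminus (the future C5), and the LUMO of ynone 17 is largest at the alkoxy-bearing β-carbon (the future C6), so a normal-demand [4+2] cycloaddition, concerted but asynchronous or stepwise through a Mukaiyama-Michael zwitterion, should form C5-C6 and C1-C2. This gives the bicyclo[2.2.2]octa-2,5-diene 18, whose only saturated bridge is the former CH2-CH2 unit of the diene. Further heating should bring about a retro-Diels-Alder reaction that expels this bridge as ethylene and leaves ring A aromatic; loss of the alkyne instead only regenerates the partners, so ethylene loss is the sole productive exit (Alder-Rickert reaction). Ring A is closed by an intermolecular cycloaddition of two components, not by cyclisation of a chain, and the two bridgehead stereocentres of 18 are racemic and vanish on aromatisation, so no stereocentre is set. The selectivity needed is regiochemical, and it is secured because both donor oxygens of the diene reinforce the same terminus and the ynone is polarised toward its β-carbon. The first stage is held at 80 °C because an alkynyl ether with β-hydrogens can lose propene by a retro-ene reaction at higher temperature; once it has become the enol ether of 18 this path is closed and the temperature can be raised. The closest known reaction type is the Alder-Rickert synthesis of phenols from 2-silyloxycyclohexa-1,3-dienes and acetylenic ketones or esters.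

**Step 10**
Reactants: 19 [4-(tert-butyldimethylsilyloxy)-2-(methoxymethoxy)-3,5-bis(3-methylbut-2-enyl)-6-(propan-2-yloxy)phenyl][4-(methoxymethoxy)phenyl]methanone
Product: 21 [4-methoxy-2-(methoxymethoxy)-3,5-bis(3-methylbut-2-enyl)-6-(propan-2-yloxy)phenyl][4-(methoxymethoxy)phenyl]methanone, via caesium phenoxide 20 (not isolated)
Conditions: CsF (3 equiv), MeI (5 equiv), DMF, 0 °C → rt
Reagents that add atoms: iodomethane, CI
Why: fluoride cleaves the aryl silyl ether to the phenoxide 20, which is methylated in the same flask (Williamson ether synthesis); O4 is the only oxygen unmasked, so the methyl group can go nowhere else, and acetals, isopropyl ether, ketone and prenyl groups are inert.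

**Step 11**
Reactants: 21 [4-methoxy-2-(methoxymethoxy)-3,5-bis(3-methylbut-2-enyl)-6-(propan-2-yloxy)phenyl][4-(methoxymethoxy)phenyl]methanone
Product: 22 [2,6-dihydroxy-4-methoxy-3,5-bis(3-methylbut-2-enyl)phenyl](4-hydroxyphenyl)methanone (vismiaphenone D)
Conditions: BCl3 (6 equiv), CH2Cl2, −78 → −30 °C; then aq. NaHCO3, −78 °C → rt
Reagents that add atoms: none
Why: Lewis-acid dealkylation: BCl3 cleaves both acetals and ionises the secondary isopropyl ether, a cleavage that needs no chelation and so should still proceed after O2 has closed a boron chelate with the ketone. The primary methyl ether at O4 has no chelating neighbour and should be much slower at or below −30 °C, and the low temperature and basic quench are chosen to spare the prenyl groups.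

## Compound list

1 | cyclohexane-1,3-dione | O=C1CCCC(=O)C1 | starting material
2 | 1-bromo-3-methylbut-2-ene (prenyl bromide) | CC(C)=CCBr | starting material
3 | 2-(3-methylbut-2-enyl)cyclohexane-1,3-dione | CC(C)=CCC1C(=O)CCCC1=O | intermediate
4 | 3-(methoxymethoxy)-2-(3-methylbut-2-enyl)cyclohex-2-en-1-one | COCOC1=C(CC=C(C)C)C(=O)CCC1 | intermediate
5 | lithium 5-(methoxymethoxy)-6-(3-methylbut-2-enyl)cyclohexa-1,5-dien-1-olate | [Li+].[O-]C1=CCCC(OCOC)=C1CC=C(C)C | intermediate (not isolated)
6 | 3-(methoxymethoxy)-2,6-bis(3-methylbut-2-enyl)cyclohex-2-en-1-one (racemic) | COCOC1=C(CC=C(C)C)C(=O)C(CC=C(C)C)CC1 | intermediate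
7 | lithium 5-(methoxymethoxy)-2,6-bis(3-methylbut-2-enyl)cyclohexa-1,5-dien-1-olate | [Li+].[O-]C1=C(CC=C(C)C)CCC(OCOC)=C1CC=C(C)C | intermediate (not isolated)
8 | 3-(tert-butyldimethylsilyloxy)-1-(methoxymethoxy)-2,4-bis(3-methylbut-2-enyl)cyclohexa-1,3-diene | COCOC1=C(CC=C(C)C)C(O[Si](C)(C)C(C)(C)C)=C(CC=C(C)C)CC1 | intermediate
9 | 4-hydroxybenzaldehyde | O=Cc1ccc(O)cc1 | starting material
10 | 4-(methoxymethoxy)benzaldehyde | COCOc1ccc(C=O)cc1 | intermediate
11 | propan-2-ol | CC(C)O | starting material
12 | trichloroethylene | ClC=C(Cl)Cl | starting material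
13 | dichloroacetylene | ClC#CCl | intermediate (not isolated)
14 | 2-[(E)-1,2-dichloroethenoxy]propane | CC(C)O/C(Cl)=C\Cl | intermediate
15 | lithium 2-(propan-2-yloxy)ethynide | [Li+].[C-]#COC(C)C | intermediate (not isolated)
16 | 1-[4-(methoxymethoxy)phenyl]-3-(propan-2-yloxy)prop-2-yn-1-ol (racemic) | CC(C)OC#CC(O)c1ccc(OCOC)cc1 | intermediate
17 | 1-[4-(methoxymethoxy)phenyl]-3-(propan-2-yloxy)prop-2-yn-1-one | CC(C)OC#CC(=O)c1ccc(OCOC)cc1 | intermediate
18 | [5-(tert-butyldimethylsilyloxy)-1-(methoxymethoxy)-4,6-bis(3-methylbut-2-enyl)-3-(propan-2-yloxy)bicyclo[2.2.2]octa-2,5-dien-2-yl][4-(methoxymethoxy)phenyl]methanone (racemic) | COCOC12CCC(CC=C(C)C)(C(O[Si](C)(C)C(C)(C)C)=C1CC=C(C)C)C(OC(C)C)=C2C(=O)c1ccc(OCOC)cc1 | intermediate (not isolated)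
19 | [4-(tert-butyldimethylsilyloxy)-2-(methoxymethoxy)-3,5-bis(3-methylbut-2-enyl)-6-(propan-2-yloxy)phenyl][4-(methoxymethoxy)phenyl]methanone | CC(C)Oc1c(CC=C(C)C)c(O[Si](C)(C)C(C)(C)C)c(CC=C(C)C)c(OCOC)c1C(=O)c1ccc(OCOC)cc1 | intermediate
20 | caesium 4-[4-(methoxymethoxy)benzoyl]-3-(methoxymethoxy)-2,6-bis(3-methylbut-2-enyl)-5-(propan-2-yloxy)phenolate | [Cs+].[O-]c1c(CC=C(C)C)c(OC(C)C)c(C(=O)c2ccc(OCOC)cc2)c(OCOC)c1CC=C(C)C | intermediate (not isolated)
21 | [4-methoxy-2-(methoxymethoxy)-3,5-bis(3-methylbut-2-enyl)-6-(propan-2-yloxy)phenyl][4-(methoxymethoxy)phenyl]methanone | COc1c(CC=C(C)C)c(OC(C)C)c(C(=O)c2ccc(OCOC)cc2)c(OCOC)c1CC=C(C)C | intermediate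
22 | [2,6-dihydroxy-4-methoxy-3,5-bis(3-methylbut-2-enyl)phenyl](4-hydroxyphenyl)methanone (vismiaphenone D) | COc1c(CC=C(C)C)c(O)c(C(=O)c2ccc(O)cc2)c(O)c1CC=C(C)C | target

## Step count and least certain steps

Total step count: 11. Longest linear sequence: 7 steps (steps 1, 2, 3, 4, 9, 10, 11).

**Step 9 (key step).** The cycloaddition may be too slow at the temperature the alkynyl ether tolerates, because both new bonds go to fully substituted carbons and the alkyne is donor-substituted. Retro-ene loss of propene from 17, 1,5-hydrogen shifts in the diene, or arrest at an open-chain Michael adduct would then take over.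
Fallback, setting out from 5 (made from 4 as in step 3) and 17 and returning at 21: the second prenyl group is taken off the nucleophilic diene terminus and added after aromatisation. Dienolate 5 would be silylated (TBSCl, DMPU) instead of alkylated, to give 3-(tert-butyldimethylsilyloxy)-1-(methoxymethoxy)-2-(3-methylbut-2-enyl)cyclohexa-1,3-diene F1, whose reacting terminus is an unsubstituted CH. With 17 under the conditions of step 9 this would pass through [5-(tert-butyldimethylsilyloxy)-1-(methoxymethoxy)-6-(3-methylbut-2-enyl)-3-(propan-2-yloxy)bicyclo[2.2.2]octa-2,5-dien-2-yl][4-(methoxymethoxy)phenyl]methanone F2 and, after loss of ethylene, give [4-(tert-butyldimethylsilyloxy)-2-(methoxymethoxy)-3-(3-methylbut-2-enyl)-6-(propan-2-yloxy)phenyl][4-(methoxymethoxy)phenyl]methanone F3. Bu4NF buffered with AcOH would free [4-hydroxy-2-(methoxymethoxy)-3-(3-methylbut-2-enyl)-6-(propan-2-yloxy)phenyl][4-(methoxymethoxy)phenyl]methanone F4. Its sodium salt (NaH, toluene) would be C-alkylated by 2 at C5, the only open position ortho to the phenoxide, to give [4-hydroxy-2-(methoxymethoxy)-3,5-bis(3-methylbut-2-enyl)-6-(propan-2-yloxy)phenyl][4-(methoxymethoxy)phenyl]methanone F5. MeI and K2CO3 in acetone would then convert F5 into 21.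

**Step 11.** Cyclisation of a prenyl group onto the neighbouring phenol oxygen, or addition of HCl across a prenyl double bond, may occur during the reaction or the quench. Slow cleavage of the hindered methyl ether at O4 is possible if the mixture warms.
Fallback, setting out from 12 and 10 and returning at 22: O6 is carried as a 2-(trimethylsilyl)ethyl ether, which fluoride removes, so no Lewis acid is needed at the end. 2-(Trimethylsilyl)ethanol would replace 11 in step 6 and give {2-[(E)-1,2-dichloroethenoxy]ethyl}trimethylsilane F6. n-BuLi would convert it into lithium 2-[2-(trimethylsilyl)ethoxy]ethynide F7, which would add to 10 to give 1-[4-(methoxymethoxy)phenyl]-3-[2-(trimethylsilyl)ethoxy]prop-2-yn-1-ol F8, and MnO2 would give 1-[4-(methoxymethoxy)phenyl]-3-[2-(trimethylsilyl)ethoxy]prop-2-yn-1-one F9. With 8 under the conditions of step 9 (first stage at or below 70 °C) the adduct [5-(tert-butyldimethylsilyloxy)-1-(methoxymethoxy)-4,6-bis(3-methylbut-2-enyl)-3-[2-(trimethylsilyl)ethoxy]bicyclo[2.2.2]octa-2,5-dien-2-yl][4-(methoxymethoxy)phenyl]methanone F10 and then {4-(tert-butyldimethylsilyloxy)-2-(methoxymethoxy)-3,5-bis(3-methylbut-2-enyl)-6-[2-(trimethylsilyl)ethoxy]phenyl}[4-(methoxymethoxy)phenyl]methanone F11 would form. K2CO3 and MeI in DMF-MeOH would exchange the aryl silyl ether for a methyl ether and give {4-methoxy-2-(methoxymethoxy)-3,5-bis(3-methylbut-2-enyl)-6-[2-(trimethylsilyl)ethoxy]phenyl}[4-(methoxymethoxy)phenyl]methanone F12. Bu4NF in DMF at 50 °C would fragment the silylethyl ether to [2-hydroxy-4-methoxy-6-(methoxymethoxy)-3,5-bis(3-methylbut-2-enyl)phenyl][4-(methoxymethoxy)phenyl]methanone F13, and HCl in MeOH at room temperature would remove both acetals to give 22.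

**Step 4.** Hydrolytic loss of the silyl enol ether during isolation, and partial deprotonation at the γ-carbon instead of the prenyl-bearing carbon, would lower the amount and purity of the diene.
Fallback, setting out from 7 and 17 and returning at 18: the diene is not isolated and the two bonds are made by enolate chemistry. 17 would be added to dienolate 7 at −78 °C, so that conjugate addition at the alkoxy-bearing alkyne carbon and closure of the resulting allenolate onto the vinylogous ester carbon (double Michael addition) give lithium 5-[4-(methoxymethoxy)benzoyl]-4-(methoxymethoxy)-1,3-bis(3-methylbut-2-enyl)-6-(propan-2-yloxy)bicyclo[2.2.2]octa-2,5-dien-2-olate F14. TBSCl with DMPU would silylate F14 in the same flask to 18, which is then heated as in the second stage of step 9.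

**Step 1.** Competing O-alkylation and double C-alkylation of the dione would cut the supply of 3.
Fallback, setting out from 2 and returning at 3: the dione is unmasked from an arene. 1,3-Dimethoxybenzene would be lithiated between its two oxygens (n-BuLi, THF, 0 °C) and alkylated with 2 to give 1,3-dimethoxy-2-(3-methylbut-2-enyl)benzene F15. Birch reduction (Li, NH3, t-BuOH, THF, −78 °C) would give 1,5-dimethoxy-6-(3-methylbut-2-enyl)cyclohexa-1,4-diene F16 with the isolated double bond untouched, and cold dilute oxalic acid in aqueous THF would hydrolyse both enol ethers to 3.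

## Further compounds

F1 | step 9 | 3-(tert-butyldimethylsilyloxy)-1-(methoxymethoxy)-2-(3-methylbut-2-enyl)cyclohexa-1,3-diene | COCOC1=C(CC=C(C)C)C(O[Si](C)(C)C(C)(C)C)=CCC1
F2 | step 9 | [5-(tert-butyldimethylsilyloxy)-1-(methoxymethoxy)-6-(3-methylbut-2-enyl)-3-(propan-2-yloxy)bicyclo[2.2.2]octa-2,5-dien-2-yl][4-(methoxymethoxy)phenyl]methanone (racemic) | COCOC12CCC(C(O[Si](C)(C)C(C)(C)C)=C1CC=C(C)C)C(OC(C)C)=C2C(=O)c1ccc(OCOC)cc1
F3 | step 9 | [4-(tert-butyldimethylsilyloxy)-2-(methoxymethoxy)-3-(3-methylbut-2-enyl)-6-(propan-2-yloxy)phenyl][4-(methoxymethoxy)phenyl]methanone | CC(C)Oc1cc(O[Si](C)(C)C(C)(C)C)c(CC=C(C)C)c(OCOC)c1C(=O)c1ccc(OCOC)cc1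
F4 | step 9 | [4-hydroxy-2-(methoxymethoxy)-3-(3-methylbut-2-enyl)-6-(propan-2-yloxy)phenyl][4-(methoxymethoxy)phenyl]methanone | CC(C)Oc1cc(O)c(CC=C(C)C)c(OCOC)c1C(=O)c1ccc(OCOC)cc1
F5 | step 9 | [4-hydroxy-2-(methoxymethoxy)-3,5-bis(3-methylbut-2-enyl)-6-(propan-2-yloxy)phenyl][4-(methoxymethoxy)phenyl]methanone | CC(C)Oc1c(CC=C(C)C)c(O)c(CC=C(C)C)c(OCOC)c1C(=O)c1ccc(OCOC)cc1
F6 | step 11 | {2-[(E)-1,2-dichloroethenoxy]ethyl}trimethylsilane | C[Si](C)(C)CCO/C(Cl)=C\Cl
F7 | step 11 | lithium 2-[2-(trimethylsilyl)ethoxy]ethynide | [Li+].[C-]#COCC[Si](C)(C)C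
F8 | step 11 | 1-[4-(methoxymethoxy)phenyl]-3-[2-(trimethylsilyl)ethoxy]prop-2-yn-1-ol (racemic) | C[Si](C)(C)CCOC#CC(O)c1ccc(OCOC)cc1
F9 | step 11 | 1-[4-(methoxymethoxy)phenyl]-3-[2-(trimethylsilyl)ethoxy]prop-2-yn-1-one | C[Si](C)(C)CCOC#CC(=O)c1ccc(OCOC)cc1
F10 | step 11 | [5-(tert-butyldimethylsilyloxy)-1-(methoxymethoxy)-4,6-bis(3-methylbut-2-enyl)-3-[2-(trimethylsilyl)ethoxy]bicyclo[2.2.2]octa-2,5-dien-2-yl][4-(methoxymethoxy)phenyl]methanone (racemic) | COCOC12CCC(CC=C(C)C)(C(O[Si](C)(C)C(C)(C)C)=C1CC=C(C)C)C(OCC[Si](C)(C)C)=C2C(=O)c1ccc(OCOC)cc1
F11 | step 11 | {4-(tert-butyldimethylsilyloxy)-2-(methoxymethoxy)-3,5-bis(3-methylbut-2-enyl)-6-[2-(trimethylsilyl)ethoxy]phenyl}[4-(methoxymethoxy)phenyl]methanone | C[Si](C)(C)CCOc1c(CC=C(C)C)c(O[Si](C)(C)C(C)(C)C)c(CC=C(C)C)c(OCOC)c1C(=O)c1ccc(OCOC)cc1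
F12 | step 11 | {4-methoxy-2-(methoxymethoxy)-3,5-bis(3-methylbut-2-enyl)-6-[2-(trimethylsilyl)ethoxy]phenyl}[4-(methoxymethoxy)phenyl]methanone | COc1c(CC=C(C)C)c(OCC[Si](C)(C)C)c(C(=O)c2ccc(OCOC)cc2)c(OCOC)c1CC=C(C)C
F13 | step 11 | [2-hydroxy-4-methoxy-6-(methoxymethoxy)-3,5-bis(3-methylbut-2-enyl)phenyl][4-(methoxymethoxy)phenyl]methanone | COc1c(CC=C(C)C)c(O)c(C(=O)c2ccc(OCOC)cc2)c(OCOC)c1CC=C(C)C
F14 | step 4 | lithium 5-[4-(methoxymethoxy)benzoyl]-4-(methoxymethoxy)-1,3-bis(3-methylbut-2-enyl)-6-(propan-2-yloxy)bicyclo[2.2.2]octa-2,5-dien-2-olate (racemic) | [Li+].[O-]C1=C(CC=C(C)C)C2(OCOC)CCC1(CC=C(C)C)C(OC(C)C)=C2C(=O)c1ccc(OCOC)cc1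
F15 | step 1 | 1,3-dimethoxy-2-(3-methylbut-2-enyl)benzene | COc1cccc(OC)c1CC=C(C)C
F16 | step 1 | 1,5-dimethoxy-6-(3-methylbut-2-enyl)cyclohexa-1,4-diene | COC1=CCC=C(OC)C1CC=C(C)C
A1 | alternative 1 | 1-[4-methoxy-2,6-bis(methoxymethoxy)-3,5-bis(3-methylbut-2-enyl)phenyl]prop-2-yn-1-one | C#CC(=O)c1c(OCOC)c(CC=C(C)C)c(OC)c(CC=C(C)C)c1OCOC
A2 | alternative 1 | (E)-1-methoxy-3-(trimethylsilyloxy)buta-1,3-diene | CO/C=C/C(=C)O[Si](C)(C)C
A3 | alternative 1 | [4-methoxy-2,6-bis(methoxymethoxy)-3,5-bis(3-methylbut-2-enyl)phenyl][4-(trimethylsilyloxy)phenyl]methanone | C[Si](C)(C)Oc1ccc(cc1)C(=O)c1c(OCOC)c(CC=C(C)C)c(OC)c(CC=C(C)C)c1OCOC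
A4 | alternative 2 | 4-methoxy-6-{2-[4-(methoxymethoxy)phenyl]-2-oxoethyl}-3,5-bis(3-methylbut-2-enyl)pyran-2-one | COc1c(CC=C(C)C)c(=O)oc(CC(=O)c2ccc(OCOC)cc2)c1CC=C(C)C
A5 | alternative 2 | methyl (2E)-3-methoxy-7-[4-(methoxymethoxy)phenyl]-2,4-bis(3-methylbut-2-enyl)-5,7-dioxohept-2-enoate (racemic) | COC(=O)/C(CC=C(C)C)=C(/OC)C(CC=C(C)C)C(=O)CC(=O)c1ccc(OCOC)cc1
A6 | alternative 2 | [2,6-dihydroxy-4-methoxy-3,5-bis(3-methylbut-2-enyl)phenyl][4-(methoxymethoxy)phenyl]methanone | COCOc1ccc(cc1)C(=O)c1c(O)c(CC=C(C)C)c(OC)c(CC=C(C)C)c1O
A7 | alternative 3 | 2-iodo-5-methoxy-1,3-bis(methoxymethoxy)-4,6-bis(3-methylbut-2-enyl)benzene | COCOc1c(I)c(OCOC)c(CC=C(C)C)c(OC)c1CC=C(C)C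
A8 | alternative 3 | carbon monoxide | [C-]#[O+]
A9 | alternative 3 | 4-hydroxyphenylboronic acid | OB(O)c1ccc(O)cc1
A10 | alternative 3 | (4-hydroxyphenyl)[4-methoxy-2,6-bis(methoxymethoxy)-3,5-bis(3-methylbut-2-enyl)phenyl]methanone | COCOc1c(C(=O)c2ccc(O)cc2)c(OCOC)c(CC=C(C)C)c(OC)c1CC=C(C)C
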